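**Retrosynthetic overview**
- Feature: in the phthalide (benzene ring A, lactone ring B) the carbonyl C1 hangs on C7a, para to O5, the middle of the three contiguous oxygens on C4, C5 and C6, and C7 is unsubstituted. The bromine of symmetrical 5-bromo-1,2,3-trimethoxybenzene therefore already sits on the future C7a, and the two carbons beside it are equivalent.
- Last disconnection: C7a–C1 and C1–O2, by carbonylative lactonization of the ortho-bromobenzyl alcohol that already carries the full side chain. Ring B is the only ring made and it is made last.
- The bromobenzyl alcohol comes from its salicylaldehyde by reduction. The O5–CH2 ether bond comes from alkylating the catechol dianion of 6-bromo-2,3-dihydroxy-4-methoxybenzaldehyde with the allylic bromide.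
- The catechol aldehyde comes from formylation of the symmetrical bromoarene and aldehyde-directed double demethylation; the aldehyde carbon becomes C3.
- The allylic bromide comes from (2E,6E)-farnesol: terminal bromohydrin, debromination, tertiary acetylation, selective primary deacetylation, bromination.

Key step: step 11

Remark: the side chain of the target is numbered from the acetate-bearing carbon, so its two E alkenes carry the locants 6 and 10. Bromohydrin 3 is racemic at C10 and that centre is removed in step 3. The bromine is not introduced by brominating a free phenol, because a phenol flanked by two ether oxygens can also brominate ortho/para to the ethers; it is bought in place on compound 8.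

**Route**

Step 1
Reactants: 1 (2E,6E)-farnesol
Product: 2 (2E,6E)-farnesyl acetate
Conditions: Ac2O, pyridine, DMAP (cat.), CH2Cl2, 0 °C to rt
Reagents that add atoms: acetic anhydride, CC(=O)OC(C)=O
Why: DMAP-catalysed acetylation of a primary allylic alcohol masks the C1 hydroxyl for the next three steps.

Step 2
Reactants: 2 (2E,6E)-farnesyl acetate
Product: 3 (2E,6E)-10-bromo-11-hydroxy-3,7,11-trimethyldodeca-2,6-dien-1-yl acetate (racemic at C10)
Conditions: NBS (1.1 equiv), THF/H2O, 0 °C
Reagents that add atoms: N-bromosuccinimide, O=C1CCC(=O)N1Br; water, O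
Why: Bromohydrin formation with NBS in aqueous THF is known to pick the terminal trisubstituted alkene of polyprenyl acetates, water opening the bromonium ion at the tertiary carbon (Markovnikov); the new centre at C10 forms racemic and is erased in step 3.

Step 3
Reactants: 3 (2E,6E)-10-bromo-11-hydroxy-3,7,11-trimethyldodeca-2,6-dien-1-yl acetate
Product: 4 (2E,6E)-11-hydroxy-3,7,11-trimethyldodeca-2,6-dien-1-yl acetate
Conditions: Bu3SnH (1.2 equiv), AIBN (cat.), toluene, 80 °C
Reagents that add atoms: none
Why: Radical chain hydrodebromination removes the secondary bromide; the C10 radical has only 4-exo or 5-endo modes toward the 6,7-alkene and is simply reduced, while the tertiary alcohol, the acetate and both E alkenes are inert.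

Step 4
Reactants: 4 (2E,6E)-11-hydroxy-3,7,11-trimethyldodeca-2,6-dien-1-yl acetate
Product: 5 (2E,6E)-3,7,11-trimethyldodeca-2,6-diene-1,11-diyl diacetate
Conditions: Ac2O, Et3N, DMAP, CH2Cl2, rt to 40 °C
Reagents that add atoms: acetic anhydride, CC(=O)OC(C)=O
Why: DMAP-catalysed acylation (Steglich-type nucleophilic catalysis) is the standard way to acetylate a hindered tertiary alcohol without ionising it.

Step 5
Reactants: 5 (2E,6E)-3,7,11-trimethyldodeca-2,6-diene-1,11-diyl diacetate
Product: 6 (6E,10E)-12-hydroxy-2,6,10-trimethyldodeca-6,10-dien-2-yl acetate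
Conditions: K2CO3 (0.2 equiv), MeOH, 0 °C
Reagents that add atoms: none
Why: Base-catalysed transesterification (Zemplén-type methanolysis) cleaves the unhindered primary allylic acetate far faster than the hindered tertiary acetate, so a short reaction at 0 °C should leave the latter in place.

Step 6
Reactants: 6 (6E,10E)-12-hydroxy-2,6,10-trimethyldodeca-6,10-dien-2-yl acetate
Product: 7 (6E,10E)-12-bromo-2,6,10-trimethyldodeca-6,10-dien-2-yl acetate
Conditions: CBr4, PPh3, CH2Cl2, 0 °C (used without storage)
Reagents that add atoms: carbon tetrabromide, BrC(Br)(Br)Br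
Why: The Appel reaction turns the primary allylic alcohol into the bromide by SN2 displacement of the oxyphosphonium group under neutral conditions, keeping the E geometry and the acid-sensitive tertiary acetate.

Step 7
Reactants: 8 5-bromo-1,2,3-trimethoxybenzene
Product: 9 6-bromo-2,3,4-trimethoxybenzaldehyde
Conditions: Cl2CHOMe, TiCl4, CH2Cl2, 0 °C; then ice/H2O
Reagents that add atoms: dichloromethyl methyl ether, COC(Cl)Cl; water, O
Why: Rieche formylation is an electrophilic aromatic substitution ortho to one methoxy group and para to another; the two open positions of 8 are equivalent by symmetry, so only one aldehyde can form and the bromine ends up ortho to the formyl group.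

Step 8
Reactants: 9 6-bromo-2,3,4-trimethoxybenzaldehyde
Product: 10 6-bromo-2,3-dihydroxy-4-methoxybenzaldehyde
Conditions: BCl3 (2.5 equiv), CH2Cl2, 0 °C to rt; then H2O
Reagents that add atoms: none
Why: Carbonyl-directed ether cleavage with BCl3 removes first the methyl ortho to the aldehyde through a six-membered boron chelate and then the neighbouring methyl through a five-membered catechol borate, while the methoxy group para to the aldehyde has no such assistance, a double demethylation known for 2,3,4-trimethoxybenzaldehyde.

Step 9
Reactants: 10 6-bromo-2,3-dihydroxy-4-methoxybenzaldehyde; 7 (6E,10E)-12-bromo-2,6,10-trimethyldodeca-6,10-dien-2-yl acetate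
Product: 12 (6E,10E)-12-(4-bromo-3-formyl-2-hydroxy-6-methoxyphenoxy)-2,6,10-trimethyldodeca-6,10-dien-2-yl acetate, via disodium catecholate 11 (not isolated)
Conditions: NaH (2.0 equiv), DMSO, rt; then 7 (1.0 equiv), rt; cold dilute aq. HCl work-up
Reagents that add atoms: none
Why: Williamson alkylation of a catechol dianion: in 11 the oxygen ortho to the formyl group is conjugated with it and chelated to sodium, so the other, more basic phenoxide (meta to the aldehyde) attacks the primary allylic bromide first in an SN2 reaction that keeps the E geometry, a regioselectivity known for dianions of 2,3-dihydroxybenzaldehydes.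

Step 10
Reactants: 12 (6E,10E)-12-(4-bromo-3-formyl-2-hydroxy-6-methoxyphenoxy)-2,6,10-trimethyldodeca-6,10-dien-2-yl acetate
Product: 13 (6E,10E)-12-[4-bromo-2-hydroxy-3-(hydroxymethyl)-6-methoxyphenoxy]-2,6,10-trimethyldodeca-6,10-dien-2-yl acetate
Conditions: NaBH4, THF/MeOH, 0 °C; aq. NH4Cl (product kept away from acid and used promptly)
Reagents that add atoms: none
Why: NaBH4 reduction of the salicylaldehyde gives the benzylic alcohol at 0 °C, where the aryl bromide, the allyl aryl ether, the alkenes and the hindered tertiary acetate do not react.

Step 11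
Reactants: 13 (6E,10E)-12-[4-bromo-2-hydroxy-3-(hydroxymethyl)-6-methoxyphenoxy]-2,6,10-trimethyldodeca-6,10-dien-2-yl acetate; 14 carbon monoxide
Product: 15 Farnesylemefuranone F, (6E,10E)-12-[(4-hydroxy-6-methoxy-1-oxo-1,3-dihydro-2-benzofuran-5-yl)oxy]-2,6,10-trimethyldodeca-6,10-dien-2-yl acetate
Conditions: Pd(OAc)2 (5 mol %), 1,1'-bis(diphenylphosphino)ferrocene (10 mol %), Et3N (3 equiv), CO (1 atm), DMF, 80 °C
Reagents that add atoms: carbon monoxide (compound 14, listed under Reactants), [C-]#[O+]
Why: Pd(OAc)2 is reduced in the flask to zerovalent palladium, which inserts into the C–Br bond of 13; CO insertion gives an aroylpalladium bromide, the ortho CH2OH attacks the acyl carbon, and Et3N takes up HBr so that the catalyst is released. This is the known palladium-catalysed carbonylative lactonization of 2-bromobenzyl alcohols to phthalides, an intramolecular alkoxycarbonylation. The one ring formed, the five-membered lactone ring B, closes by 5-exo-trig acyl substitution with formation of C7a–C1 and C1–O2; no stereocentre is created and the two E alkenes are not involved. The step needs chemoselectivity for insertion into the aryl bromide over ionisation of the allylic C–O bond of the aryl ether; the slowly ionising trisubstituted allyl terminus, the chelating diphosphine, the CO atmosphere that keeps zerovalent palladium electron-poor and the absence of a soft nucleophile should secure it. The phenol on C4 sits meta to the acyl carbon and cannot reach it, so only the benzylic hydroxyl is acylated, and the lactone orientation is fixed by the positions of Br and CH2OH in 13.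

**Compound list**

1 | (2E,6E)-farnesol, (2E,6E)-3,7,11-trimethyldodeca-2,6,10-trien-1-ol | CC(C)=CCC/C(C)=C/CC/C(C)=C/CO | starting material
2 | (2E,6E)-farnesyl acetate | CC(C)=CCC/C(C)=C/CC/C(C)=C/COC(C)=O | intermediate
3 | (2E,6E)-10-bromo-11-hydroxy-3,7,11-trimethyldodeca-2,6-dien-1-yl acetate (racemic at C10) | CC(C)(O)C(Br)CC/C(C)=C/CC/C(C)=C/COC(C)=O | intermediate
4 | (2E,6E)-11-hydroxy-3,7,11-trimethyldodeca-2,6-dien-1-yl acetate | CC(C)(O)CCC/C(C)=C/CC/C(C)=C/COC(C)=O | intermediate
5 | (2E,6E)-3,7,11-trimethyldodeca-2,6-diene-1,11-diyl diacetate | CC(=O)OC(C)(C)CCC/C(C)=C/CC/C(C)=C/COC(C)=O | intermediate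
6 | (6E,10E)-12-hydroxy-2,6,10-trimethyldodeca-6,10-dien-2-yl acetate | CC(=O)OC(C)(C)CCC/C(C)=C/CC/C(C)=C/CO | intermediate
7 | (6E,10E)-12-bromo-2,6,10-trimethyldodeca-6,10-dien-2-yl acetate | CC(=O)OC(C)(C)CCC/C(C)=C/CC/C(C)=C/CBr | intermediate
8 | 5-bromo-1,2,3-trimethoxybenzene | COc1cc(Br)cc(OC)c1OC | starting material
9 | 6-bromo-2,3,4-trimethoxybenzaldehyde | COc1cc(Br)c(C=O)c(OC)c1OC | intermediate
10 | 6-bromo-2,3-dihydroxy-4-methoxybenzaldehyde | COc1cc(Br)c(C=O)c(O)c1O | intermediate
11 | disodium 4-bromo-3-formyl-6-methoxybenzene-1,2-diolate | COc1cc(Br)c(C=O)c([O-])c1[O-].[Na+].[Na+] | intermediate (not isolated)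
12 | (6E,10E)-12-(4-bromo-3-formyl-2-hydroxy-6-methoxyphenoxy)-2,6,10-trimethyldodeca-6,10-dien-2-yl acetate | COc1cc(Br)c(C=O)c(O)c1OC/C=C(\C)CC/C=C(\C)CCCC(C)(C)OC(C)=O | intermediate
13 | (6E,10E)-12-[4-bromo-2-hydroxy-3-(hydroxymethyl)-6-methoxyphenoxy]-2,6,10-trimethyldodeca-6,10-dien-2-yl acetate | COc1cc(Br)c(CO)c(O)c1OC/C=C(\C)CC/C=C(\C)CCCC(C)(C)OC(C)=O | intermediate
14 | carbon monoxide | [C-]#[O+] | starting material
15 | Farnesylemefuranone F | COc1cc2c(c(O)c1OC/C=C(\C)CC/C=C(\C)CCCC(C)(C)OC(C)=O)COC2=O | target

**Step count and risks**

Total step count: 11. Longest linear sequence: 9 steps (steps 1 to 6, then 9, 10 and 11, from farnesol); the arene branch from 8 runs through steps 7 to 11.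

Steps most likely to fail:

1. Step 11. Zerovalent palladium may ionise the allylic C–O bond of the aryl ether faster than it inserts into the electron-rich aryl bromide, which would strip or transpose the chain or scramble the 10E alkene. The electron-rich 2-hydroxybenzyl alcohol may also lose water on heating. The fallback closes the lactone before the chain is attached and sets out from 10. Methoxycarbonylation (Pd(OAc)2, 1,1'-bis(diphenylphosphino)ferrocene, CO, MeOH, Et3N, DMF, 80 °C) should give methyl 2-formyl-3,4-dihydroxy-5-methoxybenzoate F1. NaBH4 in MeOH followed by mild acidification should reduce the aldehyde and lactonize to 4,5-dihydroxy-6-methoxy-2-benzofuran-1(3H)-one F2. Alkylation of F2 with 7 (1.0 equiv) and KHCO3 in DMF at rt should go at the 5-hydroxyl, the more acidic one because it is para to the lactone carbonyl. The fallback comes back to the route at 15.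

2. Step 9. The dianion may be alkylated at the oxygen next to the aldehyde or at both oxygens, if the two phenoxides are not discriminated well enough. The fallback makes O3 the only free hydroxyl and sets out from 10. NaBH4 (MeOH, 0 °C) should give 4-bromo-3-(hydroxymethyl)-6-methoxybenzene-1,2-diol F3. 2,2-Dimethoxypropane with catalytic pyridinium p-toluenesulfonate in acetone at rt should tie the benzylic hydroxyl and the neighbouring phenol into the six-membered acetonide 5-bromo-7-methoxy-2,2-dimethyl-4H-1,3-benzodioxin-8-ol F4. Alkylation of its single phenol with 7 (K2CO3, DMF, rt) should give (6E,10E)-12-[(5-bromo-7-methoxy-2,2-dimethyl-4H-1,3-benzodioxin-8-yl)oxy]-2,6,10-trimethyldodeca-6,10-dien-2-yl acetate F5. AcOH/THF/H2O at 40 °C should remove the acetonide. The fallback replaces steps 9 and 10 and comes back to the route at 13.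

3. Step 8. The ether cleavage may stop after the first methyl group or run on to the third, giving a mixture of phenols. The fallback cleaves all three ethers and puts one methyl back selectively; it sets out from 9. BBr3 (CH2Cl2, −78 °C to rt) should give 6-bromo-2,3,4-trihydroxybenzaldehyde F6. Treatment with Na2B4O7, NaOH and Me2SO4 in water, then dilute HCl, should methylate only the 4-hydroxyl: the borate holds the 2,3-diol, and the 4-hydroxyl, para to the aldehyde, is the most acidic. The fallback comes back to the route at 10.

**Further compounds**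

F1 | step 11 | methyl 2-formyl-3,4-dihydroxy-5-methoxybenzoate | COC(=O)c1cc(OC)c(O)c(O)c1C=O
F2 | step 11 | 4,5-dihydroxy-6-methoxy-2-benzofuran-1(3H)-one | COc1cc2c(c(O)c1O)COC2=O
F3 | step 9 | 4-bromo-3-(hydroxymethyl)-6-methoxybenzene-1,2-diol | COc1cc(Br)c(CO)c(O)c1O
F4 | step 9 | 5-bromo-7-methoxy-2,2-dimethyl-4H-1,3-benzodioxin-8-ol | COc1cc(Br)c2COC(C)(C)Oc2c1O
F5 | step 9 | (6E,10E)-12-[(5-bromo-7-methoxy-2,2-dimethyl-4H-1,3-benzodioxin-8-yl)oxy]-2,6,10-trimethyldodeca-6,10-dien-2-yl acetate | COc1cc(Br)c2COC(C)(C)Oc2c1OC/C=C(\C)CC/C=C(\C)CCCC(C)(C)OC(C)=O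
F6 | step 8 | 6-bromo-2,3,4-trihydroxybenzaldehyde | O=Cc1c(Br)cc(O)c(O)c1O
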